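Readings and results are simulated for substances that don't exist.

Slowness is what strikes me in this solid substrate: in the reagent solution it wears away over days.

in all of them: reagent 0.0347 M

| flask | solid substrate | remark | time |
|---|---|---|---|
| eta | 0.022 M | run made earlier |  |
| epsilon | 0.050 M | run made earlier |  |
| flask | 0.033 M |  | 3.0 d |

| run | time / h | solid substrate / % | mono adduct / % |
|---|---|---|---|
| eta | 8.00 | 89.1 | 1.2 |
| eta | 15.0 | 85.7 | 2.2 |
| eta | 25.0 | 80.8 | 2.2 |
| eta | 30.0 | 78.6 | 2.2 |
| eta | 40.0 | 73.6 | 2.4 |
| epsilon | 8.00 | 95.0 | 0.6 |
| epsilon | 15.0 | 93.8 | 0.9 |
| epsilon | 25.0 | 91.7 | 1.0 |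
| epsilon | 30.0 | 89.8 | 0.7 |
| epsilon | 40.0 | 88.4 | 1.1 |

(scatter of a reading: 0.3 percentage points)

- as a solid, counted per litre of solution: solid substrate
- the numbers in the tables scatter with a standard deviation of 0.3 percentage points
- at the start none of the solid substrate is in solution

* amount of solid substrate at 3.0 d, in percent of the solid substrate charged (only what is still solid)
* amount of mono adduct at 3.0 d, in percent of the solid substrate charged
* amount of other mono adduct at 3.0 d, in percent of the solid substrate charged
* amount of double product at 3.0 d, in percent of the solid substrate charged

The two runs seem to disagree. Over the same 32.0 h between first and last reading, the eta run loses 16 percentage points of its charge. The epsilon run, with 2.27 times the solid, loses 6.6 points. More solid, smaller share.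

I multiply each share by its charge. The losses per litre are 0.00341 M and 0.00330 M, nearly equal, so the loss is zero order in the solid. That gives 1.05 × 10⁻⁴ M h⁻¹: the drain, the solid lost per litre per hour in these two runs, which share one reagent charge. With that reagent charge, a run's share falls at the drain divided by its solid charge.

Read back to zero time, both lines show an early loss, on average 0.00161 M, which is 4.88 % of this flask's charge.

In the eta run, mono adduct stays flat from 2.2 % to 2.4 %, far less change than the solid shows. I freeze it, and each unit of solid that reacts then takes two of reagent. I assume the drain follows the reagent, which I put near 85.5 % of its charge midway through the readings. For this flask I then reckon 60.1 % of the reagent left at the end, and solid at 74.2 %.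

The forecast says 74.5 % solid, 1.6 % mono adduct, 1.5 % other mono adduct and 17.6 % double product, holding that “the rate doesn't depend on the solid charged”.

The flask gives 74.2 % solid, 1.40 % mono adduct, 1.21 % other mono adduct and 17.9 % double product.

    starting material + reagent → mono adduct + by-product (k = 1.60 M⁻¹ h⁻¹)
    reagent + other mono adduct → double product + by-product (k = 1.70 M⁻¹ h⁻¹)
    starting material + reagent → other mono adduct + by-product (k = 0.410 M⁻¹ h⁻¹)
    solid substrate ⇌ starting material, rate k4*(cs4 - [starting material]) while solid is left; crystals form when [starting material] > cs4 (solubility = 1.90 mM, k = 0.500 h⁻¹)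
    reagent + mono adduct → double product + by-product (k = 6.00 M⁻¹ h⁻¹)

At 1.05 d this flask's mono adduct has a half-life of 0.16 d by its passage to double product, short against the 3.0 d of the flask. It is then made 1.02 times as fast as it is used, and the steps into and out of it use reagent at a ratio of 1.0. Beyond the early 0.00161 M, the flask's own drain averages 9.59 × 10⁻⁵ M h⁻¹, below that of the runs. Taking this flask's 0.00852 M lost per litre to the neighbour with 0.020 M of solid leaves 57.4 % of its charge, and that neighbour holds 57.4 % solid.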